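**Plan** (flavan numbering: O1, C2, C3, C4, C4a, C5–C8, C8a; ring A = benzo ring, ring B = 2-aryl ring, ring C = pyran ring)
- Retrosynthesis: cut the two aryl O–CH2OMe bonds first, then C3–C4 together with C2–H (ring C), then the C2=CH2 carbon (back to an ester C=O) and the O1–C2 acyl bond (rings A and B apart), and in ring A the C4a–C4 and C8–prenyl bonds.
- Forward: ring A is dressed on 5-methoxyresorcinol by two directed lithiations (prenyl at C8, formyl at C4a) and esterified through O1 with the ring B acid. The aldehyde becomes the C4 silyl ether, the ester C=O is methylenated to an aryl 1-arylvinyl ether, ring C closes last, and the two MOM groups come off.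
- Enabling feature: C4 is a benzylic carbon on ring A with oxygen at C5 and C8a (ortho) and C7 (para), so its silyloxy group ionizes under a chiral Brønsted acid to an O-alkyl para-quinone-methide-type cation. C3, the terminal carbon of the vinyl ether on O1, is the matching nucleophile, and O1 plus the aryl group on C2 stabilize the oxocarbenium ion that results.
- Stereochemistry: the only stereocentre, C2, is set in the same operation by hydride transfer from a Hantzsch ester to that oxocarbenium ion inside its ion pair with the chiral acid anion (catalyst control); no later step touches C2.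

Key step: step 9

Assumption: the target is read as the (2R)-flavan; step 9 is written for the catalyst enantiomer that gives this configuration.

**Route**

Step 1
Reactants: 1 5-methoxybenzene-1,3-diol (5-methoxyresorcinol)
Product: 2 1-methoxy-3,5-bis(methoxymethoxy)benzene
Conditions: NaH (2.4 equiv), MOMCl (2.4 equiv), DMF, 0 °C → rt
Reagents that add atoms: chloromethyl methyl ether (MOMCl), COCCl
Why: Williamson etherification of both phenoxides with the reactive α-chloro ether should give the bis-acetal, whose OCH2OMe groups later direct the metalations.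

Step 2
Reactants: 2 1-methoxy-3,5-bis(methoxymethoxy)benzene; 3 1-bromo-3-methylbut-2-ene (prenyl bromide)
Product: 5 5-methoxy-1,3-bis(methoxymethoxy)-2-(3-methylbut-2-en-1-yl)benzene, via aryllithium 4 (not isolated)
Conditions: n-BuLi (1.1 equiv), THF, 0 °C; then CuI (10 mol %), 3, −78 °C → rt
Reagents that add atoms: none
Why: Directed ortho-metalation should occur at the carbon flanked by both OCH2OMe groups, and copper-assisted SN2 alkylation with prenyl bromide should give the unrearranged prenyl arene.

Step 3
Reactants: 5 5-methoxy-1,3-bis(methoxymethoxy)-2-(3-methylbut-2-en-1-yl)benzene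
Product: 7 6-methoxy-2,4-bis(methoxymethoxy)-3-(3-methylbut-2-en-1-yl)benzaldehyde, via aryllithium 6 (not isolated)
Conditions: n-BuLi, TMEDA, THF, −20 → 0 °C; then DMF, −78 °C → rt; H2O
Reagents that add atoms: N,N-dimethylformamide (DMF), CN(C)C=O
Why: A second directed ortho-metalation at one of the two equivalent ring C–H positions between OCH2OMe and OMe, followed by a Bouveault-type formylation with DMF, should install the future C4.

Step 4
Reactants: 7 6-methoxy-2,4-bis(methoxymethoxy)-3-(3-methylbut-2-en-1-yl)benzaldehyde
Product: 8 2-hydroxy-6-methoxy-4-(methoxymethoxy)-3-(3-methylbut-2-en-1-yl)benzaldehyde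
Conditions: HCl (0.3 M in MeOH), CH2Cl2, 0 °C, stopped at mono-cleavage
Reagents that add atoms: none
Why: The acetal ortho to the formyl group is twisted between two ortho substituents and its cleavage is assisted by hydrogen bonding to the carbonyl oxygen, so acid methanolysis should remove it well before the para acetal (chelation-assisted selective MOM cleavage).

Step 5
Reactants: 9 3-hydroxy-5-methoxybenzoic acid
Product: 11 3-methoxy-5-(methoxymethoxy)benzoic acid, via MOM ester 10 (not isolated)
Conditions: NaH (2.3 equiv), MOMCl (2.3 equiv), DMF, 0 °C; then LiOH, THF/H2O, rt; 1 M HCl to pH 4, 0 °C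
Reagents that add atoms: chloromethyl methyl ether (MOMCl), COCCl; lithium hydroxide, [Li+].[OH-]
Why: Both acidic OH groups are alkylated and hydroxide then saponifies only the acyl acetal, the aryl MOM ether being stable to base.

Step 6
Reactants: 8 2-hydroxy-6-methoxy-4-(methoxymethoxy)-3-(3-methylbut-2-en-1-yl)benzaldehyde; 11 3-methoxy-5-(methoxymethoxy)benzoic acid
Product: 12 2-formyl-3-methoxy-5-(methoxymethoxy)-6-(3-methylbut-2-en-1-yl)phenyl 3-methoxy-5-(methoxymethoxy)benzoate
Conditions: DIC, DMAP, CH2Cl2, 0 °C → rt
Reagents that add atoms: none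
Why: Steglich esterification through the N-acylpyridinium ion should acylate even the hydrogen-bonded, di-ortho-substituted phenol, forming the O1–C2 bond with the ester carbon as the future C2.

Step 7
Reactants: 12 2-formyl-3-methoxy-5-(methoxymethoxy)-6-(3-methylbut-2-en-1-yl)phenyl 3-methoxy-5-(methoxymethoxy)benzoate
Product: 13 3-methoxy-5-(methoxymethoxy)-6-(3-methylbut-2-en-1-yl)-2-[(triethylsilyloxy)methyl]phenyl 3-methoxy-5-(methoxymethoxy)benzoate
Conditions: Et3SiH (1.5 equiv), RhCl(PPh3)3 (2 mol %), toluene, 50 °C
Reagents that add atoms: triethylsilane, CC[SiH](CC)CC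
Why: Rhodium-catalysed carbonyl hydrosilylation adds Si–H across the aldehyde only and delivers the silyl ether without a free alkoxide, so the neighbouring aryl ester should not migrate, while the ester and the trisubstituted alkene are inert.

Step 8
Reactants: 13 3-methoxy-5-(methoxymethoxy)-6-(3-methylbut-2-en-1-yl)-2-[(triethylsilyloxy)methyl]phenyl 3-methoxy-5-(methoxymethoxy)benzoate
Product: 14 triethyl{[2-({1-[3-methoxy-5-(methoxymethoxy)phenyl]ethenyl}oxy)-6-methoxy-4-(methoxymethoxy)-3-(3-methylbut-2-en-1-yl)phenyl]methoxy}silane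
Conditions: Cp2TiMe2 (2.5 equiv), toluene/THF, 65 °C, dark; filtration through basic alumina
Reagents that add atoms: dimethyltitanocene (Cp2TiMe2), C[Ti](C)(C1C=CC=C1)C1C=CC=C1
Why: Petasis methylenation (Cp2Ti=CH2 adds to the ester C=O and the oxatitanacyclobutane collapses to enol ether and Cp2TiO) is established for aryl benzoates, and the non-acidic medium should spare the acetals, the silyl ether and the acid-labile product.

Step 9
Reactants: 14 triethyl{[2-({1-[3-methoxy-5-(methoxymethoxy)phenyl]ethenyl}oxy)-6-methoxy-4-(methoxymethoxy)-3-(3-methylbut-2-en-1-yl)phenyl]methoxy}silane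
Product: 16 (2R)-5-methoxy-2-[3-methoxy-5-(methoxymethoxy)phenyl]-7-(methoxymethoxy)-8-(3-methylbut-2-en-1-yl)chromane, via 4H-chromene 15 (not isolated)
Conditions: 3,3'-bis(2,4,6-triisopropylphenyl)-BINOL N-triflylphosphoramide (10 mol %, of the handedness that delivers the 2R chromane), 5 Å MS, toluene (0.01 M), −40 → 0 °C; then Hantzsch ester (diethyl 2,6-dimethyl-1,4-dihydropyridine-3,5-dicarboxylate, 1.5 equiv), 40 °C
Reagents that add atoms: none
Why: Proposed new method: the strong chiral Brønsted acid ionizes the C4–OSiEt3 bond to a benzylic cation stabilized by the oxygens at C5, C8a and C7 (O-alkyl para-quinone methide form), C3 of the vinyl ether attacks C4 in a 6-endo-trig closure of ring C that places the charge on C2 between O1 and the aryl group, and proton loss gives 4H-chromene 15 with triethylsilanol as an inert by-product. After the Hantzsch ester is added, protonation at C3 re-forms the 2-arylchroman-2-ylium ion as a contact ion pair with the chiral phosphoramidate, and hydride transfer to one face of C2 sets the (R) centre under catalyst control. The closest known reaction types are the acid-promoted Mukaiyama- and Prins-type addition of enol ethers to benzylic and quinone methide cations, and the chiral phosphoric acid/Hantzsch ester transfer hydrogenation of enamides, 2-arylquinolines and benzopyrylium ions, all of which run through C-protonation or a preformed cation followed by ion-paired hydride delivery. The closure needs C3 to beat the ring B carbons (a seven-membered Friedel–Crafts mode) and intermolecular attack by C6, which the higher nucleophilicity of the enol ether, the six-membered transition state and high dilution should secure. It also needs the vinyl ether to survive until C4 ionizes, which is why the leaving group is a silyl ether (no free hydroxyl that could add to the vinyl ether), sieves are present and the hydride donor is added only after closure so that no open-chain cation is reduced.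

Step 10
Reactants: 16 (2R)-5-methoxy-2-[3-methoxy-5-(methoxymethoxy)phenyl]-7-(methoxymethoxy)-8-(3-methylbut-2-en-1-yl)chromane
Product: 17 (2R)-2-(3-hydroxy-5-methoxyphenyl)-5-methoxy-8-(3-methylbut-2-en-1-yl)chroman-7-ol (CNP0389420.1)
Conditions: 3 M aq HCl/MeOH (1:5), 40 °C
Reagents that add atoms: none
Why: Acid-catalysed acetal methanolysis should free both phenols under conditions that prenylated flavonoids normally tolerate, and C2 (a benzylic ether on a meta-oxygenated aryl ring) should not ionize.

**Compound list**

1 | 5-methoxybenzene-1,3-diol (5-methoxyresorcinol) | COc1cc(O)cc(O)c1 | starting material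
2 | 1-methoxy-3,5-bis(methoxymethoxy)benzene | COCOc1cc(OC)cc(OCOC)c1 | intermediate
3 | 1-bromo-3-methylbut-2-ene (prenyl bromide) | CC(C)=CCBr | starting material
4 | [4-methoxy-2,6-bis(methoxymethoxy)phenyl]lithium (formed in situ) | COCOc1cc(OC)cc(OCOC)c1[Li] | intermediate
5 | 5-methoxy-1,3-bis(methoxymethoxy)-2-(3-methylbut-2-en-1-yl)benzene | COCOc1cc(OC)cc(OCOC)c1CC=C(C)C | intermediate
6 | [6-methoxy-2,4-bis(methoxymethoxy)-3-(3-methylbut-2-en-1-yl)phenyl]lithium (formed in situ) | COCOc1cc(OC)c([Li])c(OCOC)c1CC=C(C)C | intermediate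
7 | 6-methoxy-2,4-bis(methoxymethoxy)-3-(3-methylbut-2-en-1-yl)benzaldehyde | COCOc1cc(OC)c(C=O)c(OCOC)c1CC=C(C)C | intermediate
8 | 2-hydroxy-6-methoxy-4-(methoxymethoxy)-3-(3-methylbut-2-en-1-yl)benzaldehyde | COCOc1cc(OC)c(C=O)c(O)c1CC=C(C)C | intermediate
9 | 3-hydroxy-5-methoxybenzoic acid | COc1cc(O)cc(C(=O)O)c1 | starting material
10 | methoxymethyl 3-methoxy-5-(methoxymethoxy)benzoate (formed in situ) | COCOC(=O)c1cc(OC)cc(OCOC)c1 | intermediate
11 | 3-methoxy-5-(methoxymethoxy)benzoic acid | COCOc1cc(OC)cc(C(=O)O)c1 | intermediate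
12 | 2-formyl-3-methoxy-5-(methoxymethoxy)-6-(3-methylbut-2-en-1-yl)phenyl 3-methoxy-5-(methoxymethoxy)benzoate | COCOc1cc(OC)cc(C(=O)Oc2c(CC=C(C)C)c(OCOC)cc(OC)c2C=O)c1 | intermediate
13 | 3-methoxy-5-(methoxymethoxy)-6-(3-methylbut-2-en-1-yl)-2-[(triethylsilyloxy)methyl]phenyl 3-methoxy-5-(methoxymethoxy)benzoate | COCOc1cc(OC)cc(C(=O)Oc2c(CC=C(C)C)c(OCOC)cc(OC)c2CO[Si](CC)(CC)CC)c1 | intermediate
14 | triethyl{[2-({1-[3-methoxy-5-(methoxymethoxy)phenyl]ethenyl}oxy)-6-methoxy-4-(methoxymethoxy)-3-(3-methylbut-2-en-1-yl)phenyl]methoxy}silane | COCOc1cc(OC)cc(C(=C)Oc2c(CC=C(C)C)c(OCOC)cc(OC)c2CO[Si](CC)(CC)CC)c1 | intermediate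
15 | 5-methoxy-2-[3-methoxy-5-(methoxymethoxy)phenyl]-7-(methoxymethoxy)-8-(3-methylbut-2-en-1-yl)-4H-chromene (formed in situ) | COCOc1cc(OC)cc(C2=CCc3c(OC)cc(OCOC)c(CC=C(C)C)c3O2)c1 | intermediate
16 | (2R)-5-methoxy-2-[3-methoxy-5-(methoxymethoxy)phenyl]-7-(methoxymethoxy)-8-(3-methylbut-2-en-1-yl)chromane | COCOc1cc(OC)cc([C@H]2CCc3c(OC)cc(OCOC)c(CC=C(C)C)c3O2)c1 | intermediate
17 | (2R)-2-(3-hydroxy-5-methoxyphenyl)-5-methoxy-8-(3-methylbut-2-en-1-yl)chroman-7-ol | COc1cc(O)cc([C@H]2CCc3c(OC)cc(O)c(CC=C(C)C)c3O2)c1 | target

**Count**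

Total step count: 10. Longest linear sequence: 9 steps (steps 1–4 and 6–10; step 5 is the ring B branch).

**Three steps most likely to fail**

1. Step 9 (Proposed new method). The vinyl ether may be consumed by C-protonation and capture of the open-chain oxocarbenium ion before C4 ionizes. Facial selectivity may also be poor, because the oxocarbenium ion offers the chiral anion no hydrogen bond. The fallback uses known chemistry, sets out from compounds 8 and 11, and comes back at compound 16.
   - Acid 11 with MeLi (2.2 equiv, THF, −78 → 0 °C) should give the methyl ketone 1-[3-methoxy-5-(methoxymethoxy)phenyl]ethan-1-one F1.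
   - Claisen–Schmidt condensation of F1 with aldehyde 8 (KOH, EtOH, rt) should make the C3–C4 bond as a C=C bond in (E)-3-[2-hydroxy-6-methoxy-4-(methoxymethoxy)-3-(3-methylbut-2-en-1-yl)phenyl]-1-[3-methoxy-5-(methoxymethoxy)phenyl]prop-2-en-1-one F2.
   - Homogeneous hydrogenation (H2, RhCl(PPh3)3, benzene/EtOH) should reduce the disubstituted enone alkene ahead of the trisubstituted prenyl alkene, giving 3-[2-hydroxy-6-methoxy-4-(methoxymethoxy)-3-(3-methylbut-2-en-1-yl)phenyl]-1-[3-methoxy-5-(methoxymethoxy)phenyl]propan-1-one F3.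
   - Noyori transfer hydrogenation (RuCl[(S,S)-TsDPEN](p-cymene), HCO2H/Et3N) should give, by analogy with acetophenone, (1S)-3-[2-hydroxy-6-methoxy-4-(methoxymethoxy)-3-(3-methylbut-2-en-1-yl)phenyl]-1-[3-methoxy-5-(methoxymethoxy)phenyl]propan-1-ol F4.
   - Intramolecular Mitsunobu etherification (PPh3, DIAD, THF, 0 °C) should close ring C at O1–C2 with inversion to the (2R)-flavan 16.

2. Step 7. Addition to the di-ortho-substituted, electron-rich aldehyde may be slow, and the higher temperature then needed may bring decarbonylation or attack on the aryl ester. The fallback changes the order of events, sets out from compound 8, and comes back at compound 13.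
   - NaBH4 (MeOH, 0 °C) should give 2-(hydroxymethyl)-3-methoxy-5-(methoxymethoxy)-6-(3-methylbut-2-en-1-yl)phenol F5.
   - Et3SiCl (1.05 equiv) with imidazole (CH2Cl2, −20 °C) should silylate the primary hydroxyl ahead of the hindered phenol, giving 3-methoxy-5-(methoxymethoxy)-6-(3-methylbut-2-en-1-yl)-2-[(triethylsilyloxy)methyl]phenol F6.
   - Steglich esterification of F6 with acid 11 (DIC, DMAP) should give 13.

3. Step 3. The base may deprotonate the benzylic-allylic CH2 of the prenyl group, which lies between the two directing acetals, instead of the ring C–H. The fallback replaces metalation by electrophilic substitution, sets out from compound 5, and comes back at compound 7. Vilsmeier–Haack formylation (POCl3, DMF, 0 °C; aq NaOAc) should attack one of the two equivalent, strongly activated ring positions between OMe and OCH2OMe. It makes no new compound (F0).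

**Further compounds**

F1 | step 9 | 1-[3-methoxy-5-(methoxymethoxy)phenyl]ethan-1-one | COCOc1cc(OC)cc(C(C)=O)c1
F2 | step 9 | (E)-3-[2-hydroxy-6-methoxy-4-(methoxymethoxy)-3-(3-methylbut-2-en-1-yl)phenyl]-1-[3-methoxy-5-(methoxymethoxy)phenyl]prop-2-en-1-one | COCOc1cc(OC)cc(C(=O)/C=C/c2c(OC)cc(OCOC)c(CC=C(C)C)c2O)c1
F3 | step 9 | 3-[2-hydroxy-6-methoxy-4-(methoxymethoxy)-3-(3-methylbut-2-en-1-yl)phenyl]-1-[3-methoxy-5-(methoxymethoxy)phenyl]propan-1-one | COCOc1cc(OC)cc(C(=O)CCc2c(OC)cc(OCOC)c(CC=C(C)C)c2O)c1
F4 | step 9 | (1S)-3-[2-hydroxy-6-methoxy-4-(methoxymethoxy)-3-(3-methylbut-2-en-1-yl)phenyl]-1-[3-methoxy-5-(methoxymethoxy)phenyl]propan-1-ol | COCOc1cc(OC)cc([C@@H](O)CCc2c(OC)cc(OCOC)c(CC=C(C)C)c2O)c1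
F5 | step 7 | 2-(hydroxymethyl)-3-methoxy-5-(methoxymethoxy)-6-(3-methylbut-2-en-1-yl)phenol | COCOc1cc(OC)c(CO)c(O)c1CC=C(C)C
F6 | step 7 | 3-methoxy-5-(methoxymethoxy)-6-(3-methylbut-2-en-1-yl)-2-[(triethylsilyloxy)methyl]phenol | COCOc1cc(OC)c(CO[Si](CC)(CC)CC)c(O)c1CC=C(C)C
F0 | step 3 | none | none
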